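**Retrosynthetic overview**
1. The oxolane (the only ring of the target, closed last) is opened at O–C7: target 17 ⇐ p-quinone methide 16 with a free 9'-OH, the ring closure presumed in the plant; 16 is released by fluoride from the bis-silyl triacetate 14.
2. 14 ⇐ reductive opening and peracetylation of the all-trans γ-lactone 11; the two lactone oxygens (O7', O9) become the two acetates, and the silylated O9' stays distinct as the future ring oxygen.
3. 11 ⇐ lactone 9 + aldehyde 10 by a trans-selective aldol; the C7 carbinol is left uncontrolled because both epimers converge at the quinone methide.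
4. 9 ⇐ Evans syn-aldol/lactonisation of succinyl imide 3 with 4-methoxybenzaldehyde, which sets C7' and C8' absolutely.
5. Ring order: temporary γ-lactone first (step 2, stereochemical template), oxolane last (step 7).

Assumption: lignan numbering is used for atom labels (C7–C9 = 4-hydroxyphenyl unit, C7'–C9' = 4-methoxyphenyl unit); the target is the (7R,8S,7'S,8'R) all-trans oxolane; aldehyde 10 is bought.

**Step 1**
Reactants: 1 (S)-4-benzyl-1,3-oxazolidin-2-one; 2 methyl 4-chloro-4-oxobutanoate
Product: 3 methyl 4-[(4S)-4-benzyl-2-oxo-1,3-oxazolidin-3-yl]-4-oxobutanoate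
Conditions: n-BuLi, THF, −78 °C; then 2, −78 → 0 °C
Reagents that add atoms: methyl 4-chloro-4-oxobutanoate, COC(=O)CCC(Cl)=O
Why: N-acylation of the lithiated oxazolidinone by the acid chloride (far more electrophilic than the methyl ester) gives the imide, and no stereocentre is formed.

**Step 2**
Reactants: 3 succinyl imide; 4 4-methoxybenzaldehyde
Product: 6 (4S)-4-benzyl-3-{[(2S,3S)-2-(4-methoxyphenyl)-5-oxooxolan-3-yl]carbonyl}-1,3-oxazolidin-2-one, via syn-aldol adduct 5 (not isolated)
Conditions: Bu2BOTf, i-Pr2NEt, CH2Cl2, 0 °C; 4, −78 → 0 °C → rt; pH 7 buffer, MeOH, H2O2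
Reagents that add atoms: 4-methoxybenzaldehyde, COc1ccc(C=O)cc1
Why: Evans syn-aldol reaction in which soft enolisation gives the chelated Z-boron enolate of the imide only, the benzyl group of the (S)-auxiliary directs the aldehyde to one face of a Zimmerman–Traxler chair to set C7' (S) and C8' (syn), and the γ-hydroxy ester 5 then closes with loss of methanol to the 2,3-trans lactone.

**Step 3**
Reactants: 6 lactone imide
Product: 7 (4R,5S)-4-(hydroxymethyl)-5-(4-methoxyphenyl)oxolan-2-one
Conditions: NaBH4, THF/H2O (4:1), 0 °C → rt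
Reagents that add atoms: none
Why: Borohydride reduction of the activated exocyclic imide carbonyl (reductive removal of the oxazolidinone, which is recovered) gives the primary alcohol while the much less electrophilic γ-lactone is kept, and no stereocentre is touched.

**Step 4**
Reactants: 7 hydroxymethyl lactone; 8 chlorotriethylsilane
Product: 9 (4R,5S)-5-(4-methoxyphenyl)-4-[(triethylsilyloxy)methyl]oxolan-2-one
Conditions: Et3SiCl, imidazole, CH2Cl2, 0 °C
Reagents that add atoms: chlorotriethylsilane, CC[Si](CC)(CC)Cl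
Why: Silylation of the only hydroxyl masks the future ring oxygen O9' so that it stays distinct from the two lactone oxygens that will become the acetates, and no stereocentre is formed.

**Step 5**
Reactants: 9 silylated lactone; 10 4-(tert-butyldimethylsilyloxy)benzaldehyde
Product: 11 (3R,4R,5S)-3-{(RS)-[4-(tert-butyldimethylsilyloxy)phenyl](hydroxy)methyl}-5-(4-methoxyphenyl)-4-[(triethylsilyloxy)methyl]oxolan-2-one
Conditions: LiN(i-Pr)2, THF, −78 °C; 10, −78 °C; NH4Cl (aq), −78 °C
Reagents that add atoms: 4-(tert-butyldimethylsilyloxy)benzaldehyde, CC(C)(C)[Si](C)(C)Oc1ccc(C=O)cc1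
Why: Aldol addition of the lithium lactone enolate, in which the aldehyde adds to the face anti to the neighbouring CH2OSiEt3 group and so sets C8 trans to C8' (all-trans lactone), while the C7 carbinol forms as an epimer mixture that is deliberately not controlled because both epimers later give the same quinone methide.

**Step 6**
Reactants: 11 aldol lactone; 12 acetic anhydride
Product: 14 (1S,2R,3S,4RS)-3-(acetoxymethyl)-4-[4-(tert-butyldimethylsilyloxy)phenyl]-1-(4-methoxyphenyl)-2-[(triethylsilyloxy)methyl]butane-1,4-diyl diacetate, via triol 13 (not isolated)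
Conditions: LiBH4, THF, 0 °C → rt; then AcOH (quench), Ac2O, pyridine, DMAP, 0 °C → rt
Reagents that add atoms: acetic anhydride, CC(=O)OC(C)=O
Why: Hydride reduction opens the lactone to triol 13 without touching the silyl ethers, and exhaustive DMAP-catalysed acetylation in the same flask turns the two former lactone oxygens (O9, O7') into the acetates of the target and the C7 hydroxyl into the leaving group for the last step, with no stereocentre changed.

**Step 7**
Reactants: 14 bis-silyl triacetate
Product: 17 [(2R,3S,4R)-4-[(S)-acetoxy(4-methoxyphenyl)methyl]-2-(4-hydroxyphenyl)oxolan-3-yl]methyl acetate (target), via desilylated phenol 15 (not isolated), via p-quinone methide 16 (not isolated)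
Conditions: Bu4NF (2.5 equiv), THF, 0 °C → rt; NH4Cl (aq)
Reagents that add atoms: none
Why: Proposed new method: fluoride removes both silyl groups, the phenoxide expels the benzylic C7 acetate (1,6-elimination) to give p-quinone methide 16 from either C7 epimer, and the freed 9'-hydroxyl adds 5-exo to the methide carbon (intramolecular oxa-1,6-conjugate addition) with the quinoid ring pseudo-equatorial and anti to the C8 acetoxymethyl group, so that C7 is set R (2,3-trans, all-trans oxolane) and the phenol is regenerated; the closest known reactions are fluoride-triggered quinone methide release from 4-silyloxybenzyl esters and quinone methide or benzylic cation cyclisations of lignan triols to 7,9'-epoxylignans.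

**Compound list**
1 | (S)-4-benzyl-1,3-oxazolidin-2-one | O=C1N[C@@H](Cc2ccccc2)CO1 | starting material
2 | methyl 4-chloro-4-oxobutanoate | COC(=O)CCC(Cl)=O | starting material
3 | methyl 4-[(4S)-4-benzyl-2-oxo-1,3-oxazolidin-3-yl]-4-oxobutanoate | COC(=O)CCC(=O)N1[C@@H](Cc2ccccc2)COC1=O | intermediate
4 | 4-methoxybenzaldehyde | COc1ccc(C=O)cc1 | starting material
5 | methyl (3S)-4-[(4S)-4-benzyl-2-oxo-1,3-oxazolidin-3-yl]-3-[(S)-hydroxy(4-methoxyphenyl)methyl]-4-oxobutanoate (syn-aldol adduct, not isolated) | COc1ccc([C@@H](O)[C@H](CC(=O)OC)C(=O)N2[C@@H](Cc3ccccc3)COC2=O)cc1 | intermediate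
6 | (4S)-4-benzyl-3-{[(2S,3S)-2-(4-methoxyphenyl)-5-oxooxolan-3-yl]carbonyl}-1,3-oxazolidin-2-one | COc1ccc([C@H]2OC(=O)C[C@@H]2C(=O)N3[C@@H](Cc4ccccc4)COC3=O)cc1 | intermediate
7 | (4R,5S)-4-(hydroxymethyl)-5-(4-methoxyphenyl)oxolan-2-one | COc1ccc([C@H]2OC(=O)C[C@@H]2CO)cc1 | intermediate
8 | chlorotriethylsilane | CC[Si](CC)(CC)Cl | starting material
9 | (4R,5S)-5-(4-methoxyphenyl)-4-[(triethylsilyloxy)methyl]oxolan-2-one | COc1ccc([C@H]2OC(=O)C[C@@H]2CO[Si](CC)(CC)CC)cc1 | intermediate
10 | 4-(tert-butyldimethylsilyloxy)benzaldehyde | CC(C)(C)[Si](C)(C)Oc1ccc(C=O)cc1 | starting material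
11 | (3R,4R,5S)-3-{(RS)-[4-(tert-butyldimethylsilyloxy)phenyl](hydroxy)methyl}-5-(4-methoxyphenyl)-4-[(triethylsilyloxy)methyl]oxolan-2-one (C7 epimers) | COc1ccc([C@H]2OC(=O)[C@@H](C(O)c3ccc(O[Si](C)(C)C(C)(C)C)cc3)[C@@H]2CO[Si](CC)(CC)CC)cc1 | intermediate
12 | acetic anhydride | CC(=O)OC(C)=O | starting material
13 | (1S,2R,3S,4RS)-4-[4-(tert-butyldimethylsilyloxy)phenyl]-3-(hydroxymethyl)-1-(4-methoxyphenyl)-2-[(triethylsilyloxy)methyl]butane-1,4-diol (triol, not isolated) | COc1ccc([C@@H](O)[C@@H](CO[Si](CC)(CC)CC)[C@@H](CO)C(O)c2ccc(O[Si](C)(C)C(C)(C)C)cc2)cc1 | intermediate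
14 | (1S,2R,3S,4RS)-3-(acetoxymethyl)-4-[4-(tert-butyldimethylsilyloxy)phenyl]-1-(4-methoxyphenyl)-2-[(triethylsilyloxy)methyl]butane-1,4-diyl diacetate | COc1ccc([C@@H](OC(C)=O)[C@@H](CO[Si](CC)(CC)CC)[C@@H](COC(C)=O)C(OC(C)=O)c2ccc(O[Si](C)(C)C(C)(C)C)cc2)cc1 | intermediate
15 | (1S,2R,3S,4RS)-3-(acetoxymethyl)-2-(hydroxymethyl)-4-(4-hydroxyphenyl)-1-(4-methoxyphenyl)butane-1,4-diyl diacetate (desilylated phenol, not isolated) | COc1ccc([C@@H](OC(C)=O)[C@@H](CO)[C@@H](COC(C)=O)C(OC(C)=O)c2ccc(O)cc2)cc1 | intermediate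
16 | 4-[(2S,3R,4S)-4-acetoxy-2-(acetoxymethyl)-3-(hydroxymethyl)-4-(4-methoxyphenyl)butylidene]cyclohexa-2,5-dien-1-one (p-quinone methide, not isolated) | COc1ccc([C@@H](OC(C)=O)[C@@H](CO)[C@@H](COC(C)=O)C=C2C=CC(=O)C=C2)cc1 | intermediate
17 | [(2R,3S,4R)-4-[(S)-acetoxy(4-methoxyphenyl)methyl]-2-(4-hydroxyphenyl)oxolan-3-yl]methyl acetate | COc1ccc([C@@H](OC(C)=O)[C@H]2CO[C@@H](c3ccc(O)cc3)[C@@H]2COC(C)=O)cc1 | target

**Totals**
Total step count: 7. Longest linear sequence: 7 (fully linear from 1).

**Three steps most likely to fail**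

Step 7 (fluoride cascade). The quinone methide may form before the triethylsilyl ether is cleaved and be lost to hydration, tautomerisation to the 4-hydroxystyrene or oligomers. An acetyl group may also migrate to the freed 9'-OH, and the 2,3-trans selectivity may be incomplete. The fallback generates the same quinone methide oxidatively, with the nucleophile already free, and sets out from 9. The enolate of 9 (LiN(i-Pr)2, THF, −78 °C) is alkylated anti to the CH2OSiEt3 group with commercial 4-(tert-butyldimethylsilyloxy)benzyl bromide to give (3S,4R,5S)-3-[4-(tert-butyldimethylsilyloxy)benzyl]-5-(4-methoxyphenyl)-4-[(triethylsilyloxy)methyl]oxolan-2-one F1. LiBH4 opens the lactone to (1S,2R,3S)-3-[4-(tert-butyldimethylsilyloxy)benzyl]-1-(4-methoxyphenyl)-2-[(triethylsilyloxy)methyl]butane-1,4-diol F2. Ac2O/pyridine/DMAP gives the diacetate (1S,2R,3S)-3-(acetoxymethyl)-4-[4-(tert-butyldimethylsilyloxy)phenyl]-1-(4-methoxyphenyl)-2-[(triethylsilyloxy)methyl]butyl acetate F3. Bu4NF buffered with AcOH then removes both silyl groups without risk, since C7 carries no leaving group, to give (1S,2R,3S)-3-(acetoxymethyl)-2-(hydroxymethyl)-4-(4-hydroxyphenyl)-1-(4-methoxyphenyl)butyl acetate F4. DDQ (dioxane, rt) dehydrogenates the 4-alkylphenol of F4 to quinone methide 16, which closes to 17, where the fallback rejoins the route.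

Step 3 (NaBH4 removal of the auxiliary). The basic medium may cause translactonisation of 7 (O9' attacking the lactone carbonyl), E1cB opening or epimerisation of 6 at the imide α-carbon, or some lactone reduction. The fallback sets out from 6. LiOH/H2O2 (THF/H2O, 0 °C, then Na2SO3 and acidification) cleaves the imide to (2S,3S)-2-(4-methoxyphenyl)-5-oxooxolane-3-carboxylic acid F5. BH3·SMe2 (THF, 0 °C → rt) then reduces the acid chemoselectively under non-basic conditions, and the fallback comes back at 7.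

Step 5 (lactone aldol). The aldehyde is electron-rich, so conversion may be poor or retro-aldol may occur, and the trans selectivity at C8 could erode. The fallback is acylation followed by reduction and sets out from 9. Methyl 4-hydroxybenzoate is silylated (t-BuMe2SiCl, imidazole) to methyl 4-(tert-butyldimethylsilyloxy)benzoate F6. A crossed Claisen condensation of the enolate of 9 (2.1 equiv LiN(i-Pr)2) with F6 gives the β-keto lactone (3R,4R,5S)-3-[4-(tert-butyldimethylsilyloxy)benzoyl]-5-(4-methoxyphenyl)-4-[(triethylsilyloxy)methyl]oxolan-2-one F7, whose C8 centre equilibrates to trans through its enolate. LiBH4 reduces both ketone and lactone to triol 13 (either C7 epimer is acceptable), and acetylation in the same flask gives 14, where the fallback rejoins.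

**Further compounds**
F1 | step 7 | (3S,4R,5S)-3-[4-(tert-butyldimethylsilyloxy)benzyl]-5-(4-methoxyphenyl)-4-[(triethylsilyloxy)methyl]oxolan-2-one | COc1ccc([C@H]2OC(=O)[C@@H](Cc3ccc(O[Si](C)(C)C(C)(C)C)cc3)[C@@H]2CO[Si](CC)(CC)CC)cc1
F2 | step 7 | (1S,2R,3S)-3-[4-(tert-butyldimethylsilyloxy)benzyl]-1-(4-methoxyphenyl)-2-[(triethylsilyloxy)methyl]butane-1,4-diol | COc1ccc([C@@H](O)[C@@H](CO[Si](CC)(CC)CC)[C@@H](CO)Cc2ccc(O[Si](C)(C)C(C)(C)C)cc2)cc1
F3 | step 7 | (1S,2R,3S)-3-(acetoxymethyl)-4-[4-(tert-butyldimethylsilyloxy)phenyl]-1-(4-methoxyphenyl)-2-[(triethylsilyloxy)methyl]butyl acetate | COc1ccc([C@@H](OC(C)=O)[C@@H](CO[Si](CC)(CC)CC)[C@@H](COC(C)=O)Cc2ccc(O[Si](C)(C)C(C)(C)C)cc2)cc1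
F4 | step 7 | (1S,2R,3S)-3-(acetoxymethyl)-2-(hydroxymethyl)-4-(4-hydroxyphenyl)-1-(4-methoxyphenyl)butyl acetate | COc1ccc([C@@H](OC(C)=O)[C@@H](CO)[C@@H](COC(C)=O)Cc2ccc(O)cc2)cc1
F5 | step 3 | (2S,3S)-2-(4-methoxyphenyl)-5-oxooxolane-3-carboxylic acid | COc1ccc([C@H]2OC(=O)C[C@@H]2C(O)=O)cc1
F6 | step 5 | methyl 4-(tert-butyldimethylsilyloxy)benzoate | COC(=O)c1ccc(O[Si](C)(C)C(C)(C)C)cc1
F7 | step 5 | (3R,4R,5S)-3-[4-(tert-butyldimethylsilyloxy)benzoyl]-5-(4-methoxyphenyl)-4-[(triethylsilyloxy)methyl]oxolan-2-one | COc1ccc([C@H]2OC(=O)[C@@H](C(=O)c3ccc(O[Si](C)(C)C(C)(C)C)cc3)[C@@H]2CO[Si](CC)(CC)CC)cc1
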